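- Watch the leftover substrate: in the cedar run's last reading 4% of the charge remains beside 82% target, so 14.0% has gone elsewhere, and full conversion to target is not the end state to expect.

| flask | substrate | remark | time |
|---|---|---|---|
| maple | 0.072 M | run made earlier |  |
| birch | 0.11 M | run made earlier |  |
| cedar | 0.18 M | run made earlier |  |
| Tuesday's | 0.060 M |  | 6.0 min |
| Friday's | 0.20 M |  | 4.0 min |

- maple (time / s: target / %, substrate / %): 25.0: 50, 48; 50.0: 65, 31; 80.0: 72, 23; 90.0: 74, 21; 120: 79, 14
- birch (time / s: target / %, substrate / %): 10.0: 38, 60; 30.0: 65, 33; 60.0: 73, 17; 80.0: 77, 16; 120: 81, 11
- cedar (time / s: target / %, substrate / %): 10.0: 52, 47; 20.0: 65, 28; 30.0: 74, 22; 60.0: 79, 12; 120: 82, 4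

(standard deviation of a reading: 1.5 percentage points)

- in percentages every species weighs as the substrate in it: one target counts as two

- the winner by amount of target, in percent of the substrate charged; "neither" if no more than 2 percentage points parts them (Tuesday's / Friday's / neither)
- how much target is there at the end, in percent of the substrate charged: Tuesday's
- how much target is there at the end, in percent of the substrate charged: Friday's

- Charge and time appear to act as a product: the maple run at 25.0 s and the cedar run at 10.0 s have equal products and read 50% and 52% target, so an error in either counts alike.
- Late on, that product matters little: in the cedar run, twice the time added 3 percentage points of target.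
- The scatter matters more: at the earlier runs' scatter, a difference of two readings carries 2.1 points, more than the margin of 2 points, so one reading from each flask cannot name a winner.
- For a second-order fall, the inverse of the leftover fraction, less one, grows as K times c(substrate) as charged times time; the birch run at 30.0 s gives K = 0.615 /M/s.
- That product, the exposure D (a Damköhler number), is 13.3 for Tuesday's flask, the same as the cedar run's last reading, 13.3.
- My reckoning therefore reads Tuesday's target as 82%. Friday's D of 29.5 lies beyond the readings. Between the cedar run's last two readings, target rose 3 points while substrate fell 8 points. If the 4% left in that run's last reading went the same way, my estimate puts Friday's flask about 1.5 points above Tuesday's, less than the margin of 2 points, so I expect neither flask to win.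
- The forecast says neither, with 82% for Tuesday's and 82% for Friday's, on the ground that “the shortfall follows conversion rather than time or concentration”.
- The flasks give neither, with 81.4% for Tuesday's and 81.1% for Friday's, so the forecast held.

    2 substrate → target (k = 0.310 /M/s)
    2 substrate → homo dimer (k = 2.10 × 10⁻⁴ /M/s)
    substrate + target → side product (k = 0.0340 /M/s)

- Neither flask has come to rest. Tuesday's flask at D 13.3 holds 5.94% substrate and 12.6% side product; Friday's at D 29.5 holds 2.27% and 16.6%. Friday's flask read at 10 min, D 73.8, shows 79.6% target and 19.8% side product. At 60.0 min, Tuesday's flask has 0.121% substrate, 78.9% target and 20.9% side product. At 40.0 min, Friday's flask has 0% substrate, 78.7% target and 21.2% side product.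

(The numbers in the tables come from a simulation with constants of no real substance; the scatter is artificial.)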